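## Analysis of the target

The target is a 3-arylchroman-4-ol (an isoflavan-4-ol). Ring A of the chroman carries a free hydroxyl at C5 and a methoxy group at C7; the pyran ring (ring C: O1, C2, C3, C4, C4a, C8a) carries a hydroxyl at C4 and, at C3, ring B, a phenyl ring with 2'-methoxy, 4'-hydroxy and 5'-(3-methylbut-2-enyl) groups. The two stereocentres C3 and C4 are adjacent; the SMILES reads as (3R,4R), which places the C3 aryl group and the C4 hydroxyl on the same face of ring C (3,4-cis). The C4 carbinol is benzylic to a ring that has oxygen at both ortho positions (C5, C8a) and at the para position (C7), so it ionises easily and acid would dehydrate or epimerise it. The ortho-prenylphenol of ring B cyclises to a dimethylchroman under acid, and its trisubstituted alkene rules out hydrogenation, hydrogenolysis, electrophilic halogen and peracids once it is in place. The difficulty is to set two contiguous stereocentres, neither of them epimerisable in the product, in the cis sense and in one absolute configuration, on a scaffold whose oxygen pattern is unsymmetrical on both rings, with an end game that is neither acidic nor reductive. The strategy rests on the chain O1–C2–C3–C4 and on C4a. C4a lies between the oxygen-bearing carbons C5 and C8a, so ring A together with C4 is a 2,6-dihydroxy-4-methoxybenzaldehyde that is symmetric about the C4a–C7 axis. C2–C3 with ring B is a 1-arylethene, and a nitro group at C3 makes C2 electrophilic, then C3 nucleophilic, and can finally be exchanged for hydrogen.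

## Retrosynthetic reasoning

**19 to 18.** Only Si–O bonds are cut in the last step: 19 is traced back to the tris-silyl ether 18, in which both phenols and the C4 carbinol are masked. Silyl ethers are chosen because buffered fluoride removes them without touching the ionisable C4–O bond or the prenyl group; acetals or benzyl ethers would need acid or hydrogen.

**18 to 17.** The C3–H bond of 18 is traced back to a C3–NO2 bond in 17. The nitro group is the activating group of the ring construction and is removed by a tin hydride radical chain. The C3 radical is tertiary and benzylic, hence easy to form, and planar, so both C3 epimers of 17 converge on it. The forward reaction has to deliver hydrogen to the face opposite the C4 silyl ether, which leaves the aryl group cis to the C4 oxygen.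

**17 to 16.** The two Si–O bonds at O4 and O5 are cut. Silylating the nitro diol 16 blocks retro-Henry opening of the β-nitro carbinol. The bulky ether at C4, pushed pseudoaxial by the silyl ether at C5, also provides the facial bias needed in the radical step.

**16 to 12 and 14 (key disconnection).** O1–C2 and C3–C4 are cut. These are the two bonds of ring C that lie outside ring A and outside the C2–C3 unit, so the cut separates the molecule into its two aryl halves, each with its complete oxygen pattern. Because 14 is symmetric, the two ring A oxygens ortho to C4a need not be told apart: the phenol that adds becomes O1 and the other remains as the 5-hydroxyl, without any protecting group on ring A. The forward reaction must add a phenoxide of 14 to the CH2 terminus of the nitroalkene 12 and close the ring by Henry addition of the resulting nitronate to the formyl group. A chiral bifunctional amine–thiourea has to fix the configuration of C4; C3 may form as a mixture. Cutting C2–C3 or C4–C4a instead would leave a bond to be made at a hindered aromatic position or would not use the symmetry of ring A.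

**14 to 13.** One O–CH3 bond is cut. The 4-hydroxyl of 13 is the only one not held in a hydrogen bond to the formyl group and is the most acidic, so mono-methylation should go there.

**12 to 10 (through 11), then to 8 and 9.** The C2=C3 double bond comes from β-elimination of the nitro alcohol 10 through its mesylate 11. The C2–C3 bond of 10 is cut next: C2 is the carbon of formaldehyde 9, added to the arylnitromethane 8 in a Henry reaction. The sequence is placed directly before the key step because 12, like other 1-aryl-1-nitroethenes, oligomerises easily and should be made and used at once.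

**8 to 6 and 7.** The aryl–CH2NO2 bond is cut and is to be made by palladium-catalysed coupling of the aryl bromide 6 with nitromethane 7. The alternative cut at the benzylic C–N bond (nitrite displacement on a benzylic halide) is less attractive here, because an electron-rich benzylic halide ionises and gives much nitrite ester.

**6 to 3 and 4 (through 5), then 3 to 2 to 1.** The aryl–prenyl bond is cut. Chemoselective iodine–magnesium exchange on the bromo iodide 3 gives the arylmagnesium 5, which is allylated with prenyl bromide 4 under copper catalysis while the bromide is kept for the next coupling. The iodide comes from iodination of the bromophenol 1 at the position ortho to the hydroxyl and para to the methoxy group, followed by silylation. Halogenation must precede prenylation, because electrophilic halogen would attack the prenyl alkene. A triisopropylsilyl ether is chosen for the ring B phenol because it has to survive an ortho arylmagnesium, hot phosphate base and several amine bases, and still falls with fluoride at the end.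

## Alternatives that were turned down

**Alternative 1:** Aryne–arylacrolein annulation.
- **Disconnection:** C8a–O1 and C4a–C4 are cut, so that ring A is joined to a three-carbon enal; O1–C2 then closes by electrocyclisation.
- **Forward key step:** fluoride releases a 3,5-dioxygenated aryne from the silylaryl triflate A1. The carbonyl group of the 2-arylacrolein A2 adds across it to a benzoxete, which opens to an ortho-quinone methide; an oxa-6π electrocyclisation gives the isoflav-3-ene A3.
- **For it:** ring C is built in one step from two flat, stable partners, the oxygen next to the aryne bond dictates the regiochemistry of capture, and no sensitive nitroalkene is involved. On convergence and robustness of the bond construction it is at least as strong as the chosen route.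
- **Against it:** A3 has no stereocentre. C3 and C4 would both have to be set afterwards on the C3=C4 alkene, and the simplest hydration, hydroboration–oxidation, adds H and OH syn and would give the 3,4-trans isomer. The prenyl group is postponed to a late cross-coupling of the bromide, and the two (trimethylsilyl)ethoxymethyl ethers need acid or forcing fluoride conditions, which the C4 carbinol and the ortho-prenylphenol tolerate poorly.
- **Comparison:** at least five operations would follow the key step, against three here. The chosen strategy sets C4 in the ring-forming step and carries the prenyl group and only fluoride-labile silyl ethers from the start.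

**Alternative 2:** Photochemical vinylketene benzannulation.
- **Disconnection:** ring B is cut at C1'–C2', C3'–C4' and C4'–C5'; C2' and C3' come from an alkyne and the other four carbons from a diazo enone attached to a finished chroman.
- **Forward key step:** irradiation of the α-diazo enone A4 causes a Wolff rearrangement to a vinylketene, which adds methoxyacetylene A5 in a [2+2] sense. The 4-vinylcyclobutenone reopens, and 6π electrocyclisation with tautomerisation gives the phenol A6.
- **For it:** ring B would emerge with all four substituents placed by the mechanism, with its 4'-hydroxyl free and without aromatic substitution or cross-coupling. On regiocontrol of ring B it is stronger than any route that functionalises a benzene ring.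
- **Against it:** the stereochemical problem is untouched, because A4 already contains both stereocentres of ring C, which would need a separate asymmetric synthesis of a 3-acylchroman-4-ol. A4 is a skipped dienone whose doubly activated CH2 isomerises into conjugation under the base of a diazo transfer. Its ketene can be trapped intramolecularly by the prenyl alkene, and A5 is volatile, unstable and needed in excess under ultraviolet light.
- **Comparison:** the chosen route obtains the ring B pattern from the commercial bromophenol 1 in three ordinary steps, so building the ring de novo adds steps without solving the harder stereochemical question.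

**Alternative 3:** Carbenoid C–H insertion.
- **Disconnection:** C2–C3 is cut; C2 is the carbon of a methoxy group on ring A and C3 a carbenoid carbon between the ketone and ring B.
- **Forward key step:** a dirhodium tetracarboxylate catalyst converts the diazo ketone A7 into a carbenoid that inserts into a C–H bond of the ortho methoxy group and closes the pyranone ring of the racemic isoflavanone A8.
- **For it:** A7 comes from a deoxybenzoin by one diazo transfer, so ring C is reached in very few steps. An isoflavanone is also a good platform for the stereocentres, because transfer hydrogenation with dynamic kinetic resolution is an established way to cis-3-arylchroman-4-ols. On reliability of the stereochemical step this alternative is stronger than the chosen one.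
- **Against it:** the insertion needs a six-membered transition state into a methyl C–H bond, while the neighbouring methoxy oxygen can form an oxonium ylide and shift its methyl group, closing a five-membered ring instead; Wolff rearrangement also competes. A8 carries a methoxy group at C5 where the target has a hydroxyl, so one of three aryl methyl ethers would have to be cleaved selectively with a chelating Lewis acid in the presence of a prenyl group and a silyl ether.
- **Comparison:** the chosen strategy gives the free 5-hydroxyl directly from the symmetric aldehyde 14 and forms two ring bonds under mild organocatalysis. What it gives up is the proven dynamic kinetic resolution, which is kept as the fallback for its own stereochemical steps.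

Key step: step 8

Assumption on the chemistry: the catalyst of step 8 is 1-[3,5-bis(trifluoromethyl)phenyl]-3-[(1R,2R)-2-(dimethylamino)cyclohexyl]thiourea, and its (1R,2R) form is taken to give the (4S) carbinol of 16; the sense of induction has to be assigned on the first run, and the (1S,2S) catalyst is used instead if it proves opposite.

## Route

Step 1
Reactants: 1 4-bromo-3-methoxyphenol
Product: 2 4-bromo-2-iodo-5-methoxyphenol
Conditions: NIS, TsOH·H2O (cat.), MeCN, 0 °C to rt
Reagents that add atoms: N-iodosuccinimide, O=C1CCC(=O)N1I
Why: Electrophilic aromatic iodination; the position ortho to the hydroxyl and para to the methoxy group is the most activated and least hindered, whereas the position between the two oxygens is flanked on both sides.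

Step 2
Reactants: 2 4-bromo-2-iodo-5-methoxyphenol
Product: 3 (4-bromo-2-iodo-5-methoxyphenoxy)triisopropylsilane
Conditions: TIPSCl, imidazole, DMF, rt
Reagents that add atoms: chlorotriisopropylsilane, CC(C)[Si](Cl)(C(C)C)C(C)C
Why: Standard silylation of a phenol with a silyl chloride and imidazole; the triisopropylsilyl ether is preferred to a tert-butyldimethylsilyl ether because it must survive an ortho arylmagnesium, phosphate base at 70 °C and amine bases.

Step 3
Reactants: 3 (4-bromo-2-iodo-5-methoxyphenoxy)triisopropylsilane; 4 prenyl bromide (1-bromo-3-methylbut-2-ene)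
Product: 6 [4-bromo-5-methoxy-2-(3-methylbut-2-enyl)phenoxy]triisopropylsilane, via arylmagnesium chloride 5 (not isolated)
Conditions: iPrMgCl·LiCl, THF, −20 to 0 °C; then CuI (10 mol %), 4, 0 °C to rt
Reagents that add atoms: none
Why: Iodine–magnesium exchange is far faster at the C–I than at the C–Br bond of an electron-rich arene, so only 5 should form. Copper-catalysed allylation of the arylmagnesium with the primary allylic bromide should occur at the unhindered CH2 terminus (SN2 sense) and give the linear prenyl arene.

Step 4
Reactants: 6 [4-bromo-5-methoxy-2-(3-methylbut-2-enyl)phenoxy]triisopropylsilane; 7 nitromethane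
Product: 8 [5-methoxy-2-(3-methylbut-2-enyl)-4-(nitromethyl)phenoxy]triisopropylsilane
Conditions: Pd2(dba)3 (2.5 mol %), XPhos (6 mol %), K3PO4, 7 (10 equiv), 1,4-dioxane, 70 °C
Reagents that add atoms: none
Why: Cross-coupling of an aryl bromide with the nitronate of nitromethane (α-arylation of a nitroalkane) on zerovalent palladium with a bulky biarylphosphine. The excess of 7 suppresses a second arylation, and the trisubstituted alkene is too hindered for a Heck reaction.

Step 5
Reactants: 8 [5-methoxy-2-(3-methylbut-2-enyl)-4-(nitromethyl)phenoxy]triisopropylsilane; 9 formaldehyde (as paraformaldehyde)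
Product: 10 2-[2-methoxy-5-(3-methylbut-2-enyl)-4-(triisopropylsilyloxy)phenyl]-2-nitroethanol (racemic)
Conditions: (CH2O)n (1.0 equiv), Et3N (10 mol %), THF, 0 °C to rt
Reagents that add atoms: none
Why: Henry (nitroaldol) addition of the acidic benzylic nitroalkane to formaldehyde under amine catalysis; one equivalent of 9 limits double hydroxymethylation. The new stereocentre does not matter, because it becomes sp2 in step 6.

Step 6
Reactants: 10 2-[2-methoxy-5-(3-methylbut-2-enyl)-4-(triisopropylsilyloxy)phenyl]-2-nitroethanol
Product: 12 [5-methoxy-2-(3-methylbut-2-enyl)-4-(1-nitroethenyl)phenoxy]triisopropylsilane, via mesylate 11 (not isolated)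
Conditions: MsCl, iPr2NEt, CH2Cl2, −30 to 0 °C; cold silica pad, used at once
Reagents that add atoms: none
Why: Mesylation of the primary alcohol and E1cB elimination through the nitronate, the usual dehydration of β-nitro alcohols to nitroalkenes. 12 is not stored, because 1-aryl-1-nitroethenes oligomerise on standing or with base.

Step 7
Reactants: 13 2,4,6-trihydroxybenzaldehyde
Product: 14 2,6-dihydroxy-4-methoxybenzaldehyde
Conditions: Me2SO4 (1.0 equiv), K2CO3 (1.0 equiv), acetone, 0 °C to rt
Reagents that add atoms: dimethyl sulfate, COS(=O)(=O)OC
Why: Williamson methylation; the 4-hydroxyl is the most acidic and the only one not held in a hydrogen bond to the formyl group, so one equivalent of base and of Me2SO4 should methylate it selectively.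

Step 8
Reactants: 12 [5-methoxy-2-(3-methylbut-2-enyl)-4-(1-nitroethenyl)phenoxy]triisopropylsilane; 14 2,6-dihydroxy-4-methoxybenzaldehyde
Product: 16 (4S)-7-methoxy-3-[2-methoxy-5-(3-methylbut-2-enyl)-4-(triisopropylsilyloxy)phenyl]-3-nitrochromane-4,5-diol (both C3 epimers), via oxa-Michael adduct 15 (not isolated)
Conditions: (1R,2R)-amine–thiourea catalyst (10 mol %), 14 (1.3 equiv), CH2Cl2–PhMe, −20 °C, slow addition of 12
Reagents that add atoms: none
Why: The tertiary amine of the catalyst deprotonates one phenol of 14 while the thiourea binds the nitro group of 12, and the phenoxide adds to the unsubstituted CH2 terminus (oxa-Michael addition, O1–C2) to give the aryl-stabilised nitronate of 15. The nitronate carbon then adds to the formyl carbon, which is activated by the hydrogen bond from the remaining ortho hydroxyl (intramolecular Henry addition, C3–C4). The closest known reaction type is the amine- or amine–thiourea-catalysed oxa-Michael–Henry domino of salicylaldehydes with nitroalkenes, which leads to 3-nitrochroman-4-ols and 3-nitro-2H-chromenes. The pyran ring is closed in the Henry step by a 6-(enolexo)-exo-trig attack through a chair-like transition state. C4 is controlled by the catalyst, whose ammonium–thiourea pocket holds nitronate and aldehyde in one complex and exposes one face of the carbonyl group; C3 forms in the same event from whichever nitronate face reacts and is left uncontrolled, because it is erased in step 10. The step needs O- rather than C-alkylation of the electron-rich ring, which the deactivating formyl group and phenoxide formation should secure, and mono-addition, which the excess of 14 and the hydrogen bond holding the second hydroxyl should secure; no regiochemical choice arises, because 14 is symmetric and the unreacted hydroxyl becomes the 5-OH. Since C3 carries no hydrogen the adduct cannot dehydrate to a chromene, and the low temperature keeps retro-Henry opening slow.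

Step 9
Reactants: 16 (4S)-7-methoxy-3-[2-methoxy-5-(3-methylbut-2-enyl)-4-(triisopropylsilyloxy)phenyl]-3-nitrochromane-4,5-diol (both C3 epimers)
Product: 17 (4S)-4,5-bis(tert-butyldimethylsilyloxy)-7-methoxy-3-[2-methoxy-5-(3-methylbut-2-enyl)-4-(triisopropylsilyloxy)phenyl]-3-nitrochromane (both C3 epimers)
Conditions: TBSOTf (3 equiv), 2,6-lutidine, CH2Cl2, −40 to 0 °C
Reagents that add atoms: tert-butyldimethylsilyl trifluoromethanesulfonate, CC(C)(C)[Si](C)(C)OS(=O)(=O)C(F)(F)F
Why: Silylation with a silyl triflate and a hindered pyridine base, which is reactive enough for the hindered C4 carbinol and the phenol but not basic enough to open the β-nitro carbinol by retro-Henry cleavage. No stereocentre is touched.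

Step 10
Reactants: 17 (4S)-4,5-bis(tert-butyldimethylsilyloxy)-7-methoxy-3-[2-methoxy-5-(3-methylbut-2-enyl)-4-(triisopropylsilyloxy)phenyl]-3-nitrochromane (both C3 epimers)
Product: 18 (3R,4R)-4,5-bis(tert-butyldimethylsilyloxy)-7-methoxy-3-[2-methoxy-5-(3-methylbut-2-enyl)-4-(triisopropylsilyloxy)phenyl]chromane (3,4-cis)
Conditions: Bu3SnH (4 equiv), AIBN (in portions), PhMe, 100 °C
Reagents that add atoms: none
Why: Radical denitration of a tertiary benzylic nitro compound: Bu3Sn• adds to a nitro oxygen, the adduct fragments to Bu3SnONO and the planar C3 radical, common to both epimers of 17, and this radical takes hydrogen from Bu3SnH. The C4 silyl ether is held pseudoaxial by strain against the C5 silyl ether and the C3 aryl group. Hydrogen should therefore arrive axially on the face anti to it, leaving the aryl group equatorial and cis to the C4 oxygen, which is the (3R) configuration.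

Step 11
Reactants: 18 (3R,4R)-4,5-bis(tert-butyldimethylsilyloxy)-7-methoxy-3-[2-methoxy-5-(3-methylbut-2-enyl)-4-(triisopropylsilyloxy)phenyl]chromane
Product: 19 (3R,4R)-3-[4-hydroxy-2-methoxy-5-(3-methylbut-2-enyl)phenyl]-7-methoxychromane-4,5-diol (3,4-cis)
Conditions: Bu4NF, AcOH, THF, 0 °C to rt
Reagents that add atoms: none
Why: Fluoride cleavage of two aryl silyl ethers and one alkyl silyl ether; the AcOH buffer keeps the medium near neutral, so that the ionisable C4 carbinol and the ortho-prenylphenol see neither strong base nor acid. No stereocentre is affected.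

## Compound list

1 | 4-bromo-3-methoxyphenol | COc1cc(O)ccc1Br | starting material
2 | 4-bromo-2-iodo-5-methoxyphenol | COc1cc(O)c(I)cc1Br | intermediate
3 | (4-bromo-2-iodo-5-methoxyphenoxy)triisopropylsilane | COc1cc(O[Si](C(C)C)(C(C)C)C(C)C)c(I)cc1Br | intermediate
4 | prenyl bromide (1-bromo-3-methylbut-2-ene) | CC(C)=CCBr | starting material
5 | [5-bromo-4-methoxy-2-(triisopropylsilyloxy)phenyl]magnesium chloride (not isolated) | COc1cc(O[Si](C(C)C)(C(C)C)C(C)C)c([Mg]Cl)cc1Br | intermediate
6 | [4-bromo-5-methoxy-2-(3-methylbut-2-enyl)phenoxy]triisopropylsilane | COc1cc(O[Si](C(C)C)(C(C)C)C(C)C)c(CC=C(C)C)cc1Br | intermediate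
7 | nitromethane | C[N+](=O)[O-] | starting material
8 | [5-methoxy-2-(3-methylbut-2-enyl)-4-(nitromethyl)phenoxy]triisopropylsilane | COc1cc(O[Si](C(C)C)(C(C)C)C(C)C)c(CC=C(C)C)cc1C[N+](=O)[O-] | intermediate
9 | formaldehyde (used as paraformaldehyde) | C=O | starting material
10 | 2-[2-methoxy-5-(3-methylbut-2-enyl)-4-(triisopropylsilyloxy)phenyl]-2-nitroethanol (racemic) | COc1cc(O[Si](C(C)C)(C(C)C)C(C)C)c(CC=C(C)C)cc1C(CO)[N+](=O)[O-] | intermediate
11 | 2-[2-methoxy-5-(3-methylbut-2-enyl)-4-(triisopropylsilyloxy)phenyl]-2-nitroethyl methanesulfonate (not isolated) | COc1cc(O[Si](C(C)C)(C(C)C)C(C)C)c(CC=C(C)C)cc1C(COS(C)(=O)=O)[N+](=O)[O-] | intermediate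
12 | [5-methoxy-2-(3-methylbut-2-enyl)-4-(1-nitroethenyl)phenoxy]triisopropylsilane | C=C([N+](=O)[O-])c1cc(CC=C(C)C)c(O[Si](C(C)C)(C(C)C)C(C)C)cc1OC | intermediate
13 | 2,4,6-trihydroxybenzaldehyde | O=Cc1c(O)cc(O)cc1O | starting material
14 | 2,6-dihydroxy-4-methoxybenzaldehyde | COc1cc(O)c(C=O)c(O)c1 | intermediate
15 | 2-hydroxy-4-methoxy-6-{2-[2-methoxy-5-(3-methylbut-2-enyl)-4-(triisopropylsilyloxy)phenyl]-2-nitroethoxy}benzaldehyde (not isolated) | COc1cc(O)c(C=O)c(c1)OCC(c1cc(CC=C(C)C)c(O[Si](C(C)C)(C(C)C)C(C)C)cc1OC)[N+](=O)[O-] | intermediate
16 | (4S)-7-methoxy-3-[2-methoxy-5-(3-methylbut-2-enyl)-4-(triisopropylsilyloxy)phenyl]-3-nitrochromane-4,5-diol (both C3 epimers) | COc1cc(O)c2c(c1)OCC(c1cc(CC=C(C)C)c(O[Si](C(C)C)(C(C)C)C(C)C)cc1OC)([N+](=O)[O-])[C@H]2O | intermediate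
17 | (4S)-4,5-bis(tert-butyldimethylsilyloxy)-7-methoxy-3-[2-methoxy-5-(3-methylbut-2-enyl)-4-(triisopropylsilyloxy)phenyl]-3-nitrochromane (both C3 epimers) | COc1cc(O[Si](C)(C)C(C)(C)C)c2c(c1)OCC(c1cc(CC=C(C)C)c(O[Si](C(C)C)(C(C)C)C(C)C)cc1OC)([N+](=O)[O-])[C@H]2O[Si](C)(C)C(C)(C)C | intermediate
18 | (3R,4R)-4,5-bis(tert-butyldimethylsilyloxy)-7-methoxy-3-[2-methoxy-5-(3-methylbut-2-enyl)-4-(triisopropylsilyloxy)phenyl]chromane (3,4-cis) | COc1cc(O[Si](C)(C)C(C)(C)C)c2c(c1)OC[C@@H](c1cc(CC=C(C)C)c(O[Si](C(C)C)(C(C)C)C(C)C)cc1OC)[C@H]2O[Si](C)(C)C(C)(C)C | intermediate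
19 | (3R,4R)-3-[4-hydroxy-2-methoxy-5-(3-methylbut-2-enyl)phenyl]-7-methoxychromane-4,5-diol (3,4-cis) | COc1cc(O)c2c(c1)OC[C@@H](c1cc(CC=C(C)C)c(O)cc1OC)[C@H]2O | target

## Step count and least certain steps

Total step count: 11. Longest linear sequence: 10 steps (steps 1–6 and 8–11, from 1 to 19); step 7 is a one-step branch to 14.

**Key step (step 8).** The Henry closure joins a hindered, aryl-stabilised nitronate to a weakly electrophilic, trioxygenated benzaldehyde and is therefore reversible. Ring opening and re-closure outside the catalyst pocket would erode the enantiomeric purity at C4, and the two C3 epimers could form with opposite sense at C4. Base-induced oligomerisation of 12 would also compete with the slow oxa-Michael addition of a hydrogen-bonded phenol. The fallback moves all stereocontrol to a later, reagent-controlled reduction; it sets out from 12 and 14 and comes back at 19.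
- The annulation is run without asymmetric induction (DABCO, CH2Cl2, rt) and should give the racemic nitrochromanediol F1 as a diastereomer mixture.
- TBSCl and imidazole in DMF should silylate only the phenol, giving the 5-silyl ether F2.
- Dess–Martin periodinane should give the 3-nitrochroman-4-one F3.
- Bu3SnH and AIBN should replace the nitro group through the α-keto benzylic radical and give the racemic isoflavanone F4, whose C3 is enolisable.
- Transfer hydrogenation with RuCl[(R,R)-TsDPEN](p-cymene) in HCO2H/Et3N should, by dynamic kinetic resolution, give the cis-(3R,4R) alcohol F5; the (R,R) ligand is chosen by analogy with aryl alkyl ketones.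
- Bu4NF/AcOH then gives 19.

**Denitration (step 10).** Hydrogen transfer to the wrong face would occur if ring C did not hold the C4 silyl ether pseudoaxial, and would lead to the 3,4-trans series. Slow hydrogen transfer to the stabilised benzylic radical would allow radical dimerisation or β-scission at O1–C2. The fallback replaces substrate-controlled hydrogen transfer by dynamic kinetic resolution; it sets out from 18 obtained as a mixture with its C3 epimer and comes back at 19.
- Bu4NF/AcOH removes all silyl groups and gives the (4R)-triol as a C3 epimer mixture F6.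
- TBSCl and imidazole should re-silylate only the two phenols, giving the bis(aryl silyl ether) F7 with the hindered C4 carbinol free.
- Dess–Martin periodinane gives the isoflavanone F8, in which C3 equilibrates.
- Transfer hydrogenation with RuCl[(R,R)-TsDPEN](p-cymene) in HCO2H/Et3N should give the cis-(3R,4R) alcohol F9.
- Bu4NF/AcOH gives 19.

**Nitromethylation (step 4).** A second arylation of the product nitronate, loss of the aryl silyl ether under hot phosphate, or slow oxidative addition at the electron-rich, ortho-substituted bromide would lower the yield of 8. The fallback builds the nitromethyl group by classical steps; it sets out from 6 and comes back at 8.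
- Bromine–lithium exchange (n-BuLi, THF, −78 °C) and quenching with DMF gives the benzaldehyde F10.
- NaBH4 in MeOH gives the benzyl alcohol F11.
- CBr4 and PPh3 give the benzyl bromide F12.
- AgNO2 in Et2O at 0 °C (Victor Meyer reaction) gives 8, to be separated from the nitrite ester that an electron-rich benzylic halide also forms.

**Nitroalkene formation (step 6).** Oligomerisation of 12 by the amine base during elimination, or on concentration, would waste the ring B fragment before the key step. The fallback avoids isolating the alkene; it sets out from 10 and comes back at 16. Acetylation (Ac2O, pyridine, DMAP cat.) gives the nitro acetate F13. F13 is used in step 8 in place of 12, together with solid NaHCO3, so that 12 is released slowly by E1cB elimination in the presence of 14 and the catalyst and is consumed as it forms.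

## Further compounds

F1 | step 8 | racemic 7-methoxy-3-[2-methoxy-5-(3-methylbut-2-enyl)-4-(triisopropylsilyloxy)phenyl]-3-nitrochromane-4,5-diol (diastereomer mixture) | COc1cc(O)c2c(c1)OCC(c1cc(CC=C(C)C)c(O[Si](C(C)C)(C(C)C)C(C)C)cc1OC)([N+](=O)[O-])C2O
F2 | step 8 | racemic 5-(tert-butyldimethylsilyloxy)-7-methoxy-3-[2-methoxy-5-(3-methylbut-2-enyl)-4-(triisopropylsilyloxy)phenyl]-3-nitrochroman-4-ol (diastereomer mixture) | COc1cc(O[Si](C)(C)C(C)(C)C)c2c(c1)OCC(c1cc(CC=C(C)C)c(O[Si](C(C)C)(C(C)C)C(C)C)cc1OC)([N+](=O)[O-])C2O
F3 | step 8 | racemic 5-(tert-butyldimethylsilyloxy)-7-methoxy-3-[2-methoxy-5-(3-methylbut-2-enyl)-4-(triisopropylsilyloxy)phenyl]-3-nitrochroman-4-one | COc1cc(O[Si](C)(C)C(C)(C)C)c2c(c1)OCC(c1cc(CC=C(C)C)c(O[Si](C(C)C)(C(C)C)C(C)C)cc1OC)([N+](=O)[O-])C2=O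
F4 | step 8 | racemic 5-(tert-butyldimethylsilyloxy)-7-methoxy-3-[2-methoxy-5-(3-methylbut-2-enyl)-4-(triisopropylsilyloxy)phenyl]chroman-4-one | COc1cc(O[Si](C)(C)C(C)(C)C)c2c(c1)OCC(c1cc(CC=C(C)C)c(O[Si](C(C)C)(C(C)C)C(C)C)cc1OC)C2=O
F5 | step 8 | (3R,4R)-5-(tert-butyldimethylsilyloxy)-7-methoxy-3-[2-methoxy-5-(3-methylbut-2-enyl)-4-(triisopropylsilyloxy)phenyl]chroman-4-ol | COc1cc(O[Si](C)(C)C(C)(C)C)c2c(c1)OC[C@@H](c1cc(CC=C(C)C)c(O[Si](C(C)C)(C(C)C)C(C)C)cc1OC)[C@H]2O
F6 | step 10 | (4R)-3-[4-hydroxy-2-methoxy-5-(3-methylbut-2-enyl)phenyl]-7-methoxychromane-4,5-diol (C3 epimer mixture) | COc1cc(O)c2c(c1)OCC(c1cc(CC=C(C)C)c(O)cc1OC)[C@H]2O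
F7 | step 10 | (4R)-5-(tert-butyldimethylsilyloxy)-3-[4-(tert-butyldimethylsilyloxy)-2-methoxy-5-(3-methylbut-2-enyl)phenyl]-7-methoxychroman-4-ol (C3 epimer mixture) | COc1cc(O[Si](C)(C)C(C)(C)C)c2c(c1)OCC(c1cc(CC=C(C)C)c(O[Si](C)(C)C(C)(C)C)cc1OC)[C@H]2O
F8 | step 10 | racemic 5-(tert-butyldimethylsilyloxy)-3-[4-(tert-butyldimethylsilyloxy)-2-methoxy-5-(3-methylbut-2-enyl)phenyl]-7-methoxychroman-4-one | COc1cc(O[Si](C)(C)C(C)(C)C)c2c(c1)OCC(c1cc(CC=C(C)C)c(O[Si](C)(C)C(C)(C)C)cc1OC)C2=O
F9 | step 10 | (3R,4R)-5-(tert-butyldimethylsilyloxy)-3-[4-(tert-butyldimethylsilyloxy)-2-methoxy-5-(3-methylbut-2-enyl)phenyl]-7-methoxychroman-4-ol | COc1cc(O[Si](C)(C)C(C)(C)C)c2c(c1)OC[C@@H](c1cc(CC=C(C)C)c(O[Si](C)(C)C(C)(C)C)cc1OC)[C@H]2O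
F10 | step 4 | 2-methoxy-5-(3-methylbut-2-enyl)-4-(triisopropylsilyloxy)benzaldehyde | COc1cc(O[Si](C(C)C)(C(C)C)C(C)C)c(CC=C(C)C)cc1C=O
F11 | step 4 | [2-methoxy-5-(3-methylbut-2-enyl)-4-(triisopropylsilyloxy)phenyl]methanol | COc1cc(O[Si](C(C)C)(C(C)C)C(C)C)c(CC=C(C)C)cc1CO
F12 | step 4 | [4-(bromomethyl)-5-methoxy-2-(3-methylbut-2-enyl)phenoxy]triisopropylsilane | COc1cc(O[Si](C(C)C)(C(C)C)C(C)C)c(CC=C(C)C)cc1CBr
F13 | step 6 | 2-[2-methoxy-5-(3-methylbut-2-enyl)-4-(triisopropylsilyloxy)phenyl]-2-nitroethyl acetate | COc1cc(O[Si](C(C)C)(C(C)C)C(C)C)c(CC=C(C)C)cc1C(COC(C)=O)[N+](=O)[O-]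
A1 | alternative 1 | 5-methoxy-3-{[2-(trimethylsilyl)ethoxy]methoxy}-2-(trimethylsilyl)phenyl trifluoromethanesulfonate | COc1cc(OCOCC[Si](C)(C)C)c([Si](C)(C)C)c(OS(=O)(=O)C(F)(F)F)c1
A2 | alternative 1 | 2-(5-bromo-2-methoxy-4-{[2-(trimethylsilyl)ethoxy]methoxy}phenyl)prop-2-enal | C=C(C=O)c1cc(Br)c(OCOCC[Si](C)(C)C)cc1OC
A3 | alternative 1 | 3-(5-bromo-2-methoxy-4-{[2-(trimethylsilyl)ethoxy]methoxy}phenyl)-7-methoxy-5-{[2-(trimethylsilyl)ethoxy]methoxy}-2H-chromene | COc1cc(OCOCC[Si](C)(C)C)c2c(c1)OCC(c1cc(Br)c(OCOCC[Si](C)(C)C)cc1OC)=C2
A4 | alternative 2 | (E)-1-[(3R,4R)-4,5-bis(tert-butyldimethylsilyloxy)-7-methoxychroman-3-yl]-1-diazo-7-methylocta-3,6-dien-2-one | COc1cc(O[Si](C)(C)C(C)(C)C)c2c(c1)OC[C@@H](C(=[N+]=[N-])C(=O)/C=C/CC=C(C)C)[C@H]2O[Si](C)(C)C(C)(C)C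
A5 | alternative 2 | methoxyacetylene (methoxyethyne) | COC#C
A6 | alternative 2 | 4-[(3R,4R)-4,5-bis(tert-butyldimethylsilyloxy)-7-methoxychroman-3-yl]-5-methoxy-2-(3-methylbut-2-enyl)phenol | COc1cc(O[Si](C)(C)C(C)(C)C)c2c(c1)OC[C@@H](c1cc(CC=C(C)C)c(O)cc1OC)[C@H]2O[Si](C)(C)C(C)(C)C
A7 | alternative 3 | 2-[4-(tert-butyldimethylsilyloxy)-2-methoxy-5-(3-methylbut-2-enyl)phenyl]-2-diazo-1-(2,4,6-trimethoxyphenyl)ethanone | COc1cc(OC)c(C(=O)C(=[N+]=[N-])c2cc(CC=C(C)C)c(O[Si](C)(C)C(C)(C)C)cc2OC)c(OC)c1
A8 | alternative 3 | racemic 3-[4-(tert-butyldimethylsilyloxy)-2-methoxy-5-(3-methylbut-2-enyl)phenyl]-5,7-dimethoxychroman-4-one | COc1cc(OC)c2c(c1)OCC(c1cc(CC=C(C)C)c(O[Si](C)(C)C(C)(C)C)cc1OC)C2=O
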